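## Retrosynthetic overview

1. Feature used: in ring D (the meta-phenylene), the carbon bound to the ether oxygen of ring A and the carbon bound to the C–D bridge CH2 stand 1,3 to each other. This matches C3 and C5 of a 5-(2-arylethyl)cyclohexane-1,3-dione, and the surplus oxygen at C1 is shed as water on aromatisation.
2. 25 ⇒ (O-demethylation) arene 24 ⇒ (DDQ, dehydration, 1,2-reduction) macrocyclic 3-aryloxycyclohexenone 20.
3. 20 ⇒ seco chloroenone 19. The ring A O–C3 bond is cut, so the 18-membered ring is closed by phenoxide addition–elimination at the C–Cl carbon.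
4. 19 ⇒ dione 17 ⇒ enone 12 + diethyl malonate 13 (Michael addition, Claisen closure and decarboxylation build the ring D carbocycle); 12 ⇒ ester 10.
5. 10 ⇒ phosphonium salt 4 + aldehyde 7 (Wittig, H2: A–B bridge); 7 ⇒ 5 + 6 (Ullmann: B–O–C ether). Ring order: A, B and C are bought, the ring D carbocycle forms in step 9, the macrocycle in step 12, and ring D becomes aromatic in step 15.

Key step: step 12

Assumption: the target has no stereocentre and its 18-membered ring is taken as conformationally mobile, so nothing needs control. The sp3 centres of intermediates are carried as racemates or mixtures and are gone after step 15.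

Shorthand: Ar1 = 4-(2-methoxy-5-{2-[5-methoxy-2-(propan-2-yloxy)phenyl]ethyl}phenoxy)phenyl, that is rings A, B and C joined with the ring A oxygen as isopropyl ether.

Ring D precursor numbering: C1 carbonyl carbon, C2 vinylic CH, C3 carbon bearing Cl or OAr, C4 CH2, C5 CH bearing the bridge, C6 CH2.

## Route

Step 1
Reactants: 1 2-hydroxy-5-methoxybenzaldehyde
Product: 2 5-methoxy-2-(propan-2-yloxy)benzaldehyde
Conditions: 2-bromopropane, K2CO3, DMF, 60 °C
Reagents that add atoms: 2-bromopropane, CC(C)Br
Why: Williamson ether synthesis on the acidic salicylaldehyde phenol; the isopropyl ether is chosen because it withstands hydrogenation, hydride, alkoxide, hot aqueous acid and oxalyl chloride, yet is cleaved by BCl3 faster than an aryl methyl ether.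

Step 2
Reactants: 2 5-methoxy-2-(propan-2-yloxy)benzaldehyde
Product: 3 [5-methoxy-2-(propan-2-yloxy)phenyl]methanol
Conditions: NaBH4, MeOH, 0 °C
Reagents that add atoms: none
Why: Borohydride reduction of an aromatic aldehyde, with no other reducible group present.

Step 3
Reactants: 3 [5-methoxy-2-(propan-2-yloxy)phenyl]methanol
Product: 4 [5-methoxy-2-(propan-2-yloxy)benzyl]triphenylphosphonium bromide
Conditions: PPh3·HBr, MeCN, reflux
Reagents that add atoms: triphenylphosphine hydrobromide, [Br-].[PH+](c1ccccc1)(c1ccccc1)c1ccccc1
Why: Direct phosphonium salt formation by SN1-type substitution, in which the acid ionises the electron-rich ortho-alkoxybenzylic alcohol and PPh3 traps the benzylic electrophile, so no separate halide step is needed.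

Step 4
Reactants: 5 methyl 3-(4-hydroxyphenyl)propanoate; 6 3-bromo-4-methoxybenzaldehyde
Product: 7 methyl 3-[4-(5-formyl-2-methoxyphenoxy)phenyl]propanoate
Conditions: CuI (10 mol%), N,N-dimethylglycine·HCl (30 mol%), Cs2CO3, 1,4-dioxane, 90 °C
Reagents that add atoms: none
Why: Ligand-accelerated Ullmann diaryl ether coupling; the unhindered para-alkylphenol is a good partner for monovalent copper, and the amino acid ligand keeps the temperature low enough for the aldehyde and methyl ester to survive.

Step 5
Reactants: 4 [5-methoxy-2-(propan-2-yloxy)benzyl]triphenylphosphonium bromide; 7 methyl 3-[4-(5-formyl-2-methoxyphenoxy)phenyl]propanoate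
Product: 9 methyl 3-{4-[2-methoxy-5-(2-[5-methoxy-2-(propan-2-yloxy)phenyl]ethenyl)phenoxy]phenyl}propanoate (E/Z mixture), via benzylidene phosphorane 8 (not isolated)
Conditions: K2CO3, 18-crown-6 (cat.), CH2Cl2, reflux
Reagents that add atoms: none
Why: Wittig olefination under solid–liquid phase-transfer conditions; carbonate deprotonates the benzylic phosphonium salt but leaves the methyl ester alone, and the alkene geometry is irrelevant because the double bond is saturated next.

Step 6
Reactants: 9 stilbene ester (E/Z mixture)
Product: 10 methyl 3-(Ar1)propanoate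
Conditions: H2 (1 atm), Pd/C (10%), EtOAc, rt
Reagents that add atoms: none
Why: Catalytic hydrogenation of a stilbene to the bibenzyl; aryl isopropyl, aryl methyl and diaryl ethers and the ester are inert under these conditions.

Step 7
Reactants: 10 methyl 3-(Ar1)propanoate
Product: 11 3-(Ar1)propanal
Conditions: i-Bu2AlH (DIBAL-H, 1.05 equiv), toluene, −78 °C; MeOH, then aq. potassium sodium tartrate
Reagents that add atoms: none
Why: Partial ester reduction; the tetrahedral aluminium hemiacetal persists at −78 °C and releases the aldehyde only on quenching.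

Step 8
Reactants: 11 3-(Ar1)propanal
Product: 12 (E)-6-(Ar1)hex-3-en-2-one
Conditions: Ph3P=CHC(O)CH3, toluene, 70 °C
Reagents that add atoms: 1-(triphenylphosphoranylidene)propan-2-one, CC(=O)C=P(c1ccccc1)(c1ccccc1)c1ccccc1
Why: Wittig olefination with a stabilised ylide should give the E-enone under neutral conditions, which avoids the self-aldol of the enolisable aldehyde that a base-mediated condensation with acetone would invite.

Step 9
Reactants: 12 (E)-6-(Ar1)hex-3-en-2-one; 13 diethyl malonate
Product: 17 5-[2-(Ar1)ethyl]cyclohexane-1,3-dione, via Michael adduct 14 (not isolated), via cyclic keto ester 15 (not isolated), via cyclic keto acid 16 (not isolated)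
Conditions: NaOEt, EtOH, reflux; aq. NaOH, reflux; EtOH distilled off; aq. HCl (pH 1), 1,4-dioxane, 80 °C
Reagents that add atoms: sodium hydroxide, [Na+].[OH-] (its oxygen stands only in intermediate 16 and leaves again as CO2)
Why: Michael addition, intramolecular Claisen (Dieckmann-type) closure of the methyl ketone enolate on one ester, saponification and decarboxylation form the classical one-flask route to 5-substituted cyclohexane-1,3-diones; the stereocentres of 14 to 16 do not matter because 17 is achiral at C5.

Step 10
Reactants: 17 5-[2-(Ar1)ethyl]cyclohexane-1,3-dione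
Product: 18 rac-3-chloro-5-[2-(Ar1)ethyl]cyclohex-2-en-1-one
Conditions: (COCl)2 (1.3 equiv), CHCl3, reflux
Reagents that add atoms: oxalyl chloride, O=C(Cl)C(=O)Cl
Why: Vinylogous acid chloride formation, in which the enol is acylated and chloride displaces the activated oxygen by addition–elimination; the two carbonyl groups of 17 are enantiotopic, so one constitution forms and C5 becomes a racemic stereocentre that needs no control.

Step 11
Reactants: 18 rac-3-chloro-5-[2-(Ar1)ethyl]cyclohex-2-en-1-one
Product: 19 rac-3-chloro-5-{2-[4-(5-[2-(2-hydroxy-5-methoxyphenyl)ethyl]-2-methoxyphenoxy)phenyl]ethyl}cyclohex-2-en-1-one (seco phenol)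
Conditions: BCl3 (3 equiv), CH2Cl2, −78 to 0 °C; ice-cold water
Reagents that add atoms: none
Why: Lewis acid ether dealkylation; the secondary isopropyl group leaves the BCl3-complexed oxygen in an SN1-like way much faster than a methyl group, and chloride attack on the complexed chloroenone is degenerate, so C3–Cl should be kept.

Step 12
Reactants: 19 seco phenol chloroenone
Product: 20 rac-macrocyclic 3-aryloxycyclohex-2-en-1-one (18-membered ring; ring A oxygen on C3; C–D bridge on C5; two methyl ethers)
Conditions: Cs2CO3 (5 equiv), 4 Å MS, MeCN, 60 °C, 19 added by syringe pump over 12 h (final ca. 2 mM)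
Reagents that add atoms: none
Why: Cs2CO3 converts the only free phenol (ring A, next to the A–B bridge) into its caesium phenoxide, which adds in conjugate fashion to C3 to give an enolate with tetrahedral C3 that collapses with loss of chloride (vinylogous acyl substitution, addition–elimination at sp2 carbon). The closest known reaction type is the carbonate-mediated intermolecular preparation of 3-aryloxycyclohex-2-enones from phenols and 3-halocyclohex-2-enones; closing a large ring with it is an extension run under pseudo-high dilution, comparable to SNAr closures of macrocyclic diaryl ethers. The 18-membered ring closes in 18-exo-trig mode, because the accepting C2=C3 bond lies outside the shortest ring path O–C3–C4–C5. No stereocentre is created, since C3 returns to sp2 and racemic C5 is untouched until it is erased in step 15. The step needs O- over C-attack, 1,4- over 1,2-addition and closure over oligomerisation; the loosely paired hard phenoxide in a polar aprotic solvent and the irreversible chloride loss favour the O–C3 bond, the small C3 accepts the ortho-alkylated phenoxide, the other two phenol oxygens are masked as methyl ethers, and slow addition keeps free 19 dilute. MeCN is preferred to DMF so that no dimethylamine competes for C3, and the sieves keep water from hydrolysing the chloroenone back to the dione.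

Step 13
Reactants: 20 rac-macrocyclic 3-aryloxycyclohex-2-en-1-one
Product: 21 macrocyclic 3-aryloxycyclohex-2-en-1-ol (racemic; mixture of C1/C5 diastereomers)
Conditions: i-Bu2AlH (DIBAL-H, 1.2 equiv), CH2Cl2, −78 °C; aq. potassium sodium tartrate; used crude
Reagents that add atoms: none
Why: 1,2-Reduction of a vinylogous ester (first half of a Stork–Danheiser sequence) with an aprotic hydride and a non-acidic work-up, because the product ionises easily in acidic methanol; the C1 carbinol centre forms without control as a diastereomer mixture, which is acceptable since C1 and C5 both become sp2.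

Step 14
Reactants: 21 macrocyclic 3-aryloxycyclohex-2-en-1-ol
Product: 23 rac-macrocyclic 1-aryloxycyclohexa-1,3-diene (C3=C2–C1=C6; sp3 C4 and C5), via allylic mesylate 22 (not isolated)
Conditions: MsCl, Et3N (excess), CH2Cl2, −20 °C to rt, anhydrous; base-washed work-up
Reagents that add atoms: methanesulfonyl chloride, CS(=O)(=O)Cl (its atoms stand only in intermediate 22 and leave again on elimination)
Why: Mesylation followed by elimination; the aryloxy-stabilised allylic mesylate ionises readily and amine removes the C6 proton, and any diene formed by loss of the C4 proton would converge on the same arene in step 15.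

Step 15
Reactants: 23 rac-macrocyclic 1-aryloxycyclohexa-1,3-diene
Product: 24 dihydroptychantol A dimethyl ether
Conditions: DDQ (1.1 equiv), toluene, 0 °C to rt
Reagents that add atoms: none
Why: Dehydrogenative aromatisation; DDQ abstracts the allylic C5 hydride to give a cation stabilised by the C3 aryloxy group and C4 loses a proton, which should be far faster than oxidation of the bibenzyl bridges and also removes the last stereocentre.

Step 16
Reactants: 24 dihydroptychantol A dimethyl ether
Product: 25 dihydroptychantol A
Conditions: BBr3 (6 equiv), CH2Cl2, −78 °C to rt; H2O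
Reagents that add atoms: none
Why: Lewis acid cleavage of both aryl methyl ethers by bromide attack on the methyl groups, while the two diaryl ether bonds offer no sp3 carbon to attack and stay intact.

## Compound list

1 | 2-hydroxy-5-methoxybenzaldehyde | COc1ccc(O)c(C=O)c1 | starting material
2 | 5-methoxy-2-(propan-2-yloxy)benzaldehyde | COc1ccc(OC(C)C)c(C=O)c1 | intermediate
3 | [5-methoxy-2-(propan-2-yloxy)phenyl]methanol | COc1ccc(OC(C)C)c(CO)c1 | intermediate
4 | [5-methoxy-2-(propan-2-yloxy)benzyl]triphenylphosphonium bromide | COc1ccc(OC(C)C)c(C[P+](c2ccccc2)(c2ccccc2)c2ccccc2)c1.[Br-] | intermediate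
5 | methyl 3-(4-hydroxyphenyl)propanoate | COC(=O)CCc1ccc(O)cc1 | starting material
6 | 3-bromo-4-methoxybenzaldehyde | COc1ccc(C=O)cc1Br | starting material
7 | methyl 3-[4-(5-formyl-2-methoxyphenoxy)phenyl]propanoate | COC(=O)CCc1ccc(Oc2cc(C=O)ccc2OC)cc1 | intermediate
8 | benzylidene phosphorane from 4 (not isolated) | COc1ccc(OC(C)C)c(C=P(c2ccccc2)(c2ccccc2)c2ccccc2)c1 | intermediate
9 | stilbene ester, E/Z mixture (drawn without alkene descriptor) | COC(=O)CCc1ccc(Oc2cc(C=Cc3cc(OC)ccc3OC(C)C)ccc2OC)cc1 | intermediate
10 | methyl 3-(Ar1)propanoate | COC(=O)CCc1ccc(Oc2cc(CCc3cc(OC)ccc3OC(C)C)ccc2OC)cc1 | intermediate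
11 | 3-(Ar1)propanal | O=CCCc1ccc(Oc2cc(CCc3cc(OC)ccc3OC(C)C)ccc2OC)cc1 | intermediate
12 | (E)-6-(Ar1)hex-3-en-2-one | CC(=O)/C=C/CCc1ccc(Oc2cc(CCc3cc(OC)ccc3OC(C)C)ccc2OC)cc1 | intermediate
13 | diethyl malonate | CCOC(=O)CC(=O)OCC | starting material
14 | diethyl 2-[1-(Ar1)-5-oxohexan-3-yl]malonate, racemic (not isolated) | CCOC(=O)C(C(=O)OCC)C(CC(C)=O)CCc1ccc(Oc2cc(CCc3cc(OC)ccc3OC(C)C)ccc2OC)cc1 | intermediate
15 | ethyl 2-[2-(Ar1)ethyl]-4,6-dioxocyclohexane-1-carboxylate, racemic diastereomer mixture (not isolated) | CCOC(=O)C1C(=O)CC(=O)CC1CCc1ccc(Oc2cc(CCc3cc(OC)ccc3OC(C)C)ccc2OC)cc1 | intermediate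
16 | 2-[2-(Ar1)ethyl]-4,6-dioxocyclohexane-1-carboxylic acid, racemic diastereomer mixture (not isolated) | OC(=O)C1C(=O)CC(=O)CC1CCc1ccc(Oc2cc(CCc3cc(OC)ccc3OC(C)C)ccc2OC)cc1 | intermediate
17 | 5-[2-(Ar1)ethyl]cyclohexane-1,3-dione (achiral) | O=C1CC(=O)CC(CCc2ccc(Oc3cc(CCc4cc(OC)ccc4OC(C)C)ccc3OC)cc2)C1 | intermediate
18 | rac-3-chloro-5-[2-(Ar1)ethyl]cyclohex-2-en-1-one | COc1ccc(OC(C)C)c(c1)CCc1ccc(OC)c(c1)Oc1ccc(cc1)CCC1CC(Cl)=CC(=O)C1 | intermediate
19 | racemic seco 3-chloroenone with free ring A phenol | COc1ccc(O)c(c1)CCc1ccc(OC)c(c1)Oc1ccc(cc1)CCC1CC(Cl)=CC(=O)C1 | intermediate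
20 | racemic macrocyclic 3-aryloxycyclohex-2-en-1-one | COc1ccc2c(c1)CCc1ccc(OC)c(c1)Oc1ccc(cc1)CCC1CC(=CC(=O)C1)O2 | intermediate
21 | macrocyclic 3-aryloxycyclohex-2-en-1-ol, racemic, C1/C5 diastereomer mixture | COc1ccc2c(c1)CCc1ccc(OC)c(c1)Oc1ccc(cc1)CCC1CC(=CC(O)C1)O2 | intermediate
22 | allylic mesylate of 21 (not isolated) | COc1ccc2c(c1)CCc1ccc(OC)c(c1)Oc1ccc(cc1)CCC1CC(=CC(OS(C)(=O)=O)C1)O2 | intermediate
23 | racemic macrocyclic 1-aryloxycyclohexa-1,3-diene | COc1ccc2c(c1)CCc1ccc(OC)c(c1)Oc1ccc(cc1)CCC1CC(=CC=C1)O2 | intermediate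
24 | dihydroptychantol A dimethyl ether | COc1ccc2c(c1)CCc1ccc(OC)c(c1)Oc1ccc(cc1)CCc1cccc(c1)O2 | intermediate
25 | dihydroptychantol A | Oc1ccc2c(c1)CCc1ccc(O)c(c1)Oc1ccc(cc1)CCc1cccc(c1)O2 | target

## Step count and risks

Total step count: 16. Longest linear sequence: 15 (steps 1 to 3, then 5 to 16).

**Step 12, macrocyclisation.** Intermolecular addition–elimination may outrun closure of the 18-membered ring and lead to oligomers. Traces of water may also hydrolyse the chloroenone to the unreactive dione enolate.

The fallback sets out from 17 and returns at 24. Ring D is made aromatic first, and the O–C bond is then formed by a copper-catalysed intramolecular Ullmann coupling.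
- Ph3P·Br2 and Et3N convert 17 into the isopropyl-protected 3-bromoenone F1.
- Luche reduction (NaBH4, CeCl3·7H2O, MeOH) gives the bromo allylic alcohol F2.
- MsCl and Et3N give the bromo allylic mesylate F3, from which DBU removes methanesulfonic acid to give the bromocyclohexadiene F4.
- DDQ in warm toluene gives the seco 3-bromophenyl compound F5.
- BCl3 frees ring A to give the seco bromo phenol F6.
- CuI, N,N-dimethylglycine and Cs2CO3 in dioxane at high dilution close F6 to 24.

**Step 14, mesylation and elimination.** The aryloxy-stabilised allyl cation may be captured at C3 by adventitious water. Ring A phenol is then expelled in a Stork–Danheiser-type transposition, which reopens the macrocycle. The diene itself is prone to the same hydrolysis.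

The fallback sets out from 20 and returns at 24. The carbonyl oxygen is kept through aromatisation and removed afterwards from a robust arene.
- LiN(SiMe3)2 and Me3SiCl at −78 °C give the cross-conjugated silyl dienol ether F7.
- Saegusa–Ito oxidation (Pd(OAc)2, O2, DMSO) and tautomerisation give the macrocyclic ring D phenol F8.
- Tf2O and pyridine give the aryl triflate F9.
- Reduction with formate under zerovalent palladium catalysis (Pd(PPh3)4, HCO2H, Et3N, DMF, 80 °C) replaces the triflate by hydrogen to give 24.

**Step 11, release of the phenol.** BCl3 may activate the chloroenone towards Friedel–Crafts attack by the electron-rich rings. It may also strip the ring B methyl ether through chelation with the neighbouring ether oxygen, and the chloroenone may hydrolyse during the quench.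

The fallback sets out from 17 and returns at 19, with the order of events reversed.
- BCl3 meets the robust dione and gives the phenol dione F10.
- Only the acidic enol is then chlorinated under neutral Appel-type conditions (PPh3, CCl4, MeCN). The aryloxyphosphonium form of the phenol cannot be substituted and reverts on work-up.

## Further compounds

F1 | step 12 | rac-3-bromo-5-[2-(Ar1)ethyl]cyclohex-2-en-1-one | COc1ccc(OC(C)C)c(c1)CCc1ccc(OC)c(c1)Oc1ccc(cc1)CCC1CC(Br)=CC(=O)C1
F2 | step 12 | 3-bromo-5-[2-(Ar1)ethyl]cyclohex-2-en-1-ol, racemic diastereomer mixture | COc1ccc(OC(C)C)c(c1)CCc1ccc(OC)c(c1)Oc1ccc(cc1)CCC1CC(Br)=CC(O)C1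
F3 | step 12 | methanesulfonate of F2 | COc1ccc(OC(C)C)c(c1)CCc1ccc(OC)c(c1)Oc1ccc(cc1)CCC1CC(Br)=CC(OS(C)(=O)=O)C1
F4 | step 12 | rac-1-bromo-5-[2-(Ar1)ethyl]cyclohexa-1,3-diene | COc1ccc(OC(C)C)c(c1)CCc1ccc(OC)c(c1)Oc1ccc(cc1)CCC1CC(Br)=CC=C1
F5 | step 12 | 1-bromo-3-[2-(Ar1)ethyl]benzene | COc1ccc(OC(C)C)c(c1)CCc1ccc(OC)c(c1)Oc1ccc(cc1)CCc1cccc(Br)c1
F6 | step 12 | seco bromo phenol (F5 with free ring A phenol) | COc1ccc(O)c(c1)CCc1ccc(OC)c(c1)Oc1ccc(cc1)CCc1cccc(Br)c1
F7 | step 14 | racemic macrocyclic 1-trimethylsilyloxy-3-aryloxycyclohexa-1,3-diene (C1=C6, C2=C3) | COc1ccc2c(c1)CCc1ccc(OC)c(c1)Oc1ccc(cc1)CCC1CC(=CC(O[Si](C)(C)C)=C1)O2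
F8 | step 14 | macrocyclic ring D phenol (hydroxy group meta to both the ether oxygen and the bridge) | COc1ccc2c(c1)CCc1ccc(OC)c(c1)Oc1ccc(cc1)CCc1cc(O)cc(c1)O2
F9 | step 14 | trifluoromethanesulfonate of F8 | COc1ccc2c(c1)CCc1ccc(OC)c(c1)Oc1ccc(cc1)CCc1cc(OS(=O)(=O)C(F)(F)F)cc(c1)O2
F10 | step 11 | phenol dione (17 without the isopropyl group) | COc1ccc(O)c(c1)CCc1ccc(OC)c(c1)Oc1ccc(cc1)CCC1CC(=O)CC(=O)C1
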